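The target consists of two identical rings, A and A′, joined through one CH2 group. Both aryl C1–CH2 bonds are therefore cut at once, and the bridge carbon is traced back to ethyl formate. In 1,2-dibromo-3,4-dimethoxybenzene the future C1–H is the only ring hydrogen next to a bromine (C2–Br); the other, C6–H, lies next to the C5 methoxy group. A hindered lithium amide removes C1–H, and MgCl2 waiting in the flask fixes the anion as 2,3-dibromo-4,5-dimethoxyphenylmagnesium chloride. Two equivalents of this reagent add to the formate and give the symmetric benzhydrol in one operation. Ionic deoxygenation and cleavage of four methyl ethers complete the route.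

Key step: step 2

Remark: from compound 6 on, ring atoms are numbered as in the target (C1 bridge carbon, C2 and C3 bromine, C4 and C5 oxygen, C6 hydrogen). The target is achiral, so no stereocentre has to be set.

Step 1
Reactants: 1 4-bromo-1,2-dimethoxybenzene; 2 1,2-dibromo-1,1,2,2-tetrachloroethane
Product: 4 1,2-dibromo-3,4-dimethoxybenzene, via 6-bromo-2,3-dimethoxyphenyllithium 3 (not isolated)
Conditions: LiN(iPr)2 (commercial solution, 1.1 equiv), THF, −78 °C, 1 h; transferred by cannula into 2 (1.3 equiv), THF, −78 °C → rt
Reagents that add atoms: 1,2-dibromo-1,1,2,2-tetrachloroethane 2, ClC(Cl)(Br)C(Cl)(Cl)Br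
Why: Directed ortho-metalation followed by electrophilic bromination: C3–H of 1 lies between the bromine and a methoxy group, so inductive acidification and lithium coordination select the same hydrogen, anion 3 is already the best-stabilised positional isomer (no driving force for bromine migration), and 2 transfers a bromine to the carbanion while collapsing to tetrachloroethene.

Step 2
Reactants: 4 1,2-dibromo-3,4-dimethoxybenzene (2 equiv); 5 ethyl formate
Product: 9 bis(2,3-dibromo-4,5-dimethoxyphenyl)methanol, via 2,3-dibromo-4,5-dimethoxyphenyllithium 6 (not isolated), via 2,3-dibromo-4,5-dimethoxyphenylmagnesium chloride 7 (not isolated), via 2,3-dibromo-4,5-dimethoxybenzaldehyde 8 (not isolated)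
Conditions: MgCl2 (0.5 M in THF, 1.3 equiv), THF, −78 °C; lithium 2,2,6,6-tetramethylpiperidide (1.3 equiv, from the amine and nBuLi), 15 min; 5 (0.48 equiv relative to 4), −78 → 0 °C, 2 h; cold 1 M HCl
Reagents that add atoms: ethyl formate 5, CCOC=O
Why: The hindered lithium amide deprotonates 4 at the C–H beside bromine (deprotonative metalation of an oligobromoarene), and the MgCl2 already present turns aryllithium 6 at once into Grignard reagent 7 (in situ trapping metalation). 7 adds to the formyl carbon of 5, the magnesium hemiacetal expels ethoxide to give aldehyde 8, and 8, a better electrophile than the ester, takes up a second 7, so both aryl C1–C bonds form in one flask and the acid quench frees 9. The closest known reaction type is the double addition of an arylmagnesium halide to a formate ester to give a symmetric diarylmethanol. No ring closes, and the carbinol carbon carries two identical aryl groups, so no stereocentre arises. The selectivity needed is C1–H over C6–H: C1–H is acidified by the ortho C2–Br and the meta C3–Br, whereas C6–H has only the C5 methoxy group, whose methyl group turns toward C6–H (away from the C4 methoxy group) and screens it from a bulky base that does not rely on oxygen coordination. The immediate change from lithium to magnesium at −78 °C closes the paths open to an ortho-bromoaryllithium (bromide loss to an aryne, bromine migration), and because 5 is the limiting reagent any unused 7 returns as reusable 4 on work-up.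

Step 3
Reactants: 9 bis(2,3-dibromo-4,5-dimethoxyphenyl)methanol
Product: 10 bis(2,3-dibromo-4,5-dimethoxyphenyl)methane
Conditions: Et3SiH (3 equiv), CF3CO2H/CH2Cl2 (1:1), 0 °C → rt; aq NaHCO3
Reagents that add atoms: none
Why: Ionic hydrogenation: CF3CO2H ionises the doubly benzylic alcohol to a benzhydryl cation supported by the two para (C4) methoxy groups, Et3SiH delivers hydride to it, and aryl bromides and methyl ethers are inert to this reagent pair.

Step 4
Reactants: 10 bis(2,3-dibromo-4,5-dimethoxyphenyl)methane
Product: 11 bis(2,3-dibromo-4,5-dihydroxyphenyl)methane
Conditions: BBr3 (6 equiv), CH2Cl2, −78 °C → rt, 12 h; ice-water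
Reagents that add atoms: none
Why: Lewis-acid cleavage of aryl methyl ethers with BBr3: each ether oxygen binds boron, bromide removes the methyl group by SN2 attack, and hydrolysis of the aryl borates frees both catechols, while the C–Br bonds and the diarylmethane CH2 are not touched.

Compound list
1 | 4-bromo-1,2-dimethoxybenzene (4-bromoveratrole) | COc1ccc(Br)cc1OC | starting material
2 | 1,2-dibromo-1,1,2,2-tetrachloroethane | ClC(Cl)(Br)C(Cl)(Cl)Br | starting material
3 | 6-bromo-2,3-dimethoxyphenyllithium | [Li]c1c(Br)ccc(OC)c1OC | intermediate
4 | 1,2-dibromo-3,4-dimethoxybenzene | COc1ccc(Br)c(Br)c1OC | intermediate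
5 | ethyl formate | CCOC=O | starting material
6 | 2,3-dibromo-4,5-dimethoxyphenyllithium | COc1cc([Li])c(Br)c(Br)c1OC | intermediate
7 | 2,3-dibromo-4,5-dimethoxyphenylmagnesium chloride | COc1cc([Mg]Cl)c(Br)c(Br)c1OC | intermediate
8 | 2,3-dibromo-4,5-dimethoxybenzaldehyde | COc1cc(C=O)c(Br)c(Br)c1OC | intermediate
9 | bis(2,3-dibromo-4,5-dimethoxyphenyl)methanol | COc1cc(C(O)c2cc(OC)c(OC)c(Br)c2Br)c(Br)c(Br)c1OC | intermediate
10 | bis(2,3-dibromo-4,5-dimethoxyphenyl)methane | COc1cc(Cc2cc(OC)c(OC)c(Br)c2Br)c(Br)c(Br)c1OC | intermediate
11 | bis(2,3-dibromo-4,5-dihydroxyphenyl)methane, also 5,5′-methylenebis(3,4-dibromobenzene-1,2-diol) | Oc1cc(Cc2cc(O)c(O)c(Br)c2Br)c(Br)c(Br)c1O | target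

Total step count: 4
Longest linear sequence: 4 steps (1 → 4 → 9 → 10 → 11)

Steps most likely to fail

Step 2. Several processes can erode the coupling:
- part of the deprotonation may occur at C6–H beside the methoxy group;
- bromide may be lost, or bromine may migrate, before magnesium capture;
- metalation may stay incomplete because MgCl2 intercepts the amide;
- amide base left in the flask may destroy the formate.

All of these become visible only after the coupling. The fallback sets out from 4 and comes back at 7. Compound 4 is metalated as in step 2 but quenched with I2 to give 2,3-dibromo-1-iodo-4,5-dimethoxybenzene F1. F1 is isolated and freed from any positional isomer by recrystallisation. Its structure is checked through the expected NOE contact between the lone ring hydrogen and a methoxy group. Iodine–magnesium exchange with iPrMgCl·LiCl in THF at −40 °C should then give 7 at a fixed site, free of amine and amide base and in a known amount. Compound 5 is added as in step 2.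

Step 1. Freshly formed 4 may pass its acidic C–H proton to unreacted 3 or to residual amide during the quench, which would lead to a second bromination. Incomplete lithiation would leave 1 in the product. The fallback sets out from 3 (made from 1 as in step 1) and comes back at 4. Compound 3 is quenched with CO2 instead of a bromine donor and acidified with HCl to give 6-bromo-2,3-dimethoxybenzoic acid F2. Acid–base extraction separates F2 from all neutral material. Decarboxylative ipso-bromination of this electron-rich ortho-methoxybenzoic acid (Bu4NBr3, K3PO4, MeCN, 100 °C) then places the bromine on the carbon that carried the carboxyl group. No carbanion ever meets a polybromoarene in this sequence.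

Step 3. Ionisation may be slow, because four bromines and the out-of-plane C4 methoxy groups weaken the cation. Ether formation or Friedel–Crafts capture of the cation by a second molecule could then compete with hydride transfer. The fallback sets out from 9 and comes back at 10. SOCl2 in CH2Cl2 converts 9 into bis(2,3-dibromo-4,5-dimethoxyphenyl)chloromethane F3. NaBH4 in DMSO at rt then displaces the chloride by hydride, so activation and reduction are separated and no free cation has to persist in acid.

Further compounds
F1 | step 2 | 2,3-dibromo-1-iodo-4,5-dimethoxybenzene | COc1cc(I)c(Br)c(Br)c1OC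
F2 | step 1 | 6-bromo-2,3-dimethoxybenzoic acid | COc1ccc(Br)c(C(=O)O)c1OC
F3 | step 3 | bis(2,3-dibromo-4,5-dimethoxyphenyl)chloromethane | COc1cc(C(Cl)c2cc(OC)c(OC)c(Br)c2Br)c(Br)c(Br)c1OC
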